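Read the eta run by its balance, then count how much first nucleophile the flask's starting material can turn over.

| setting | eta | flask |
|---|---|---|
| starting material | 0.020 M | 0.040 M |
| first nucleophile | 0.028 M | 0.0280 M |
| gas | 23 mM (held) | 23 mM (held) |
| remark | run made earlier |  |
| time |  | 4.0 min |

eta run (percent of the starting material charged)

| time / s | target / % | other capture product / % | starting material / % |
|---|---|---|---|
| 12.0 | 18 | 2 | 70 |
| 25.0 | 26 | 2 | 42 |
| 40.0 | 36 | 3 | 24 |
| 50.0 | 38 | 7 | 16 |
| 60.0 | 43 | 3 | 12 |
| 80.0 | 41 | 6 | 6 |

(readings scatter by 1.5 percentage points)

- share of target in target plus other capture product at 3.0 s
- share of target in target plus other capture product at 4.0 min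
- which of target and other capture product there is more of at 4.0 min

- at the start none of the gas is in solution

In the eta run, target, other capture product and starting material leave a gap of 10.0% at 12.0 s, 42.0% at 60.0 s and 47.0% at 80.0 s. The objection is that the gap might be a pool slowly draining into target. But it is still growing late, while target stays near 42.0%, so it is treated here as a loss competing with target.

Let B be the concentration of first nucleophile. Assume target takes the share B/(B+K) of what starting material releases, where K is the balance concentration, the value of B at which target and gap grow equally. At the last two readings the gap averages 44.5%. Target and gap are totals gathered over the course of the run, so they are set against a mid-course B rather than B at those readings: the charge less half the target formed, one first nucleophile going into each target, gives 0.0238 M, and K reads 0.0252 M.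

Held at its charged B, the share gives the flask 0.0210 M of target, which is less than the 0.0280 M charged. But B falls as target forms, so that count runs high. At mid-course B is 0.0175 M, which gives 40.9% of the starting material as target. Other capture product read 5.33% late in the eta run. The flask's lower B should raise it to about 6.12%, so this reckoning puts the share at 87.0% at 4.0 min.

The forecast gives 92% (82% to 99%) at 3.0 s and 62% (35% to 88%) at 4.0 min, with target ahead: “Target probably stays ahead, but this is an extrapolation, so the range is wide.” The reckoning above stands higher at 4.0 min.

The flask gives 99.0% at 3.0 s and 84.4% at 4.0 min, with target ahead, 40.4% against 7.47%. At 4.00 min it still holds 42% of its first nucleophile and 0.036% of its starting material, which is the limiting reagent.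

    starting material → intermediate (k = 0.0330 /s)
    first nucleophile + intermediate → target (k = 41.0 /M/s)
    second nucleophile + intermediate → other capture product (k = 32.0 /M/s)
    intermediate → solvolysis product (k = 0.990 /s)
    gas ⇌ second nucleophile, rate k5*(csat - [second nucleophile]) (kL = 0.00900 /s)
    2 starting material → homo dimer (k = 0.00100 /M/s)

The same K, counted the same way for the neighbour flask charged with 0.070 M of first nucleophile, has B at 0.0553 M at mid-course and gives 68.7% as target. That neighbour flask holds 66.5% of target at 4.00 min.

Readings and results were computed on assumed constants; scatter was added.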